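(All runs stem from a simulated flask for an exercise, noise included.)

In a one-step world a product only gathers, so its readings climb with time.

| flask | starting material | protic impurity | remark | time |
|---|---|---|---|---|
| north | 10 mM | 3 mM | the very flask that is asked about, followed so far |  |
| flask | 10 mM | 3.00 mM |  | 30 h |

- north (time / h: isomer of the product / %, target / %): 1.50: 0, 6.9; 4.00: 0.4, 14.8; 8.00: 1.2, 20.8; 12.0: 0.5, 23.8

(standard deviation of a reading: 1 percentage point)

- what was read earlier has a scatter of 1 percentage point, one standard deviation

1. share of isomer of the product in isomer of the product plus target at 30 min
2. share of isomer of the product in isomer of the product plus target at 30 h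
3. which of isomer of the product and target there is more of at 30 h

Yet the north flask reads isomer of the product at 1.2% after 8.00 h and 0.5% after 12.0 h, while target climbs from 20.8% to 23.8%. The drop of 0.7 percentage points is smaller than 1.4 points, the scatter of a difference of two readings, so these readings show no real fall.

The north isomer readings are therefore summed, to 2.10%, and the target readings to 66.3%. The isomer sum over both sums gives 3.07%, the pooled share, a frozen selectivity. The isomer sum has a scatter of 2 points, so the pooled share has one of 2.9 points, and two standard deviations reach 8.92%. This reckoning takes the pooled share for 30 min and 30 h alike, with target ahead, as the ceiling stays under an even split.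

The forecast, which differs, gives 1.5% and 7% with target ahead, reckoning with “slow conversion of target to isomer”.

The north flask gives 0.264% and 1.58%, with target ahead, so its share is not frozen: the later value stands above the earlier, and both lie below the pooled share.

    starting material ⇌ other conformer (K = 0.500, k = 2.30 × 10⁻⁶ s⁻¹)
    starting material → target (k = 1.40 × 10⁻⁵ s⁻¹)
    other conformer → isomer of the product (k = 2.00 × 10⁻⁵ s⁻¹)
    2 starting material → homo dimer (k = 0.00260 M⁻¹ s⁻¹)
    target → over-reaction product (k = 3.30 × 10⁻⁸ s⁻¹)
    other conformer + protic impurity → quenched substrate (k = 0.0650 M⁻¹ s⁻¹)

At 30.0 h the north flask's other conformer goes to quenched substrate 8.1 times as fast as to isomer of the product. It stands at 0.0647% beside 4.75% of starting material.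

For a neighbour flask with 40 mM of starting material, the pooled share carried over unchanged gives 3.07%, with target ahead. That neighbour computes to 1.71% at 30 h, with target 16.4% and isomer of the product 0.287%.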